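## Retrosynthetic overview

1. Target ⇒ its 7,4′-bis-MOM ether by a final acetal cleavage. No ring is formed in the route: rings A, C and B all arrive intact in genistein.
2. Key disconnection: C1′–C2′ of the C8 side chain, between two aldehyde carbons. The 8-formyl carbon is used as a benzylic carbanion equivalent through its N–H hydrazone and attacks the carbonyl carbon of methacrolein. A chiral Ru–diphosphine catalyst sets the S carbinol centre in the same step.
3. C6–prenyl bond: direct C-alkylation of the 8-formyl compound with prenyl bromide, C6 being the only free ring-A carbon at that stage.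
4. C8–CHO bond: Duff formylation of genistein.

Assumption 1: the Duff formylation of genistein goes to C8, as iminium electrophiles generally do with 5,7-dihydroxy(iso)flavones. The regiochemistry is confirmed by HMBC before going on.

Assumption 2: the sense of induction of the chiral diphosphine in step 4 cannot be predicted from precedent. Me-BPE, 1,2-bis(trans-2,5-dimethylphospholan-1-yl)ethane, is commercially available as either enantiomer; the one that gives the S alcohol is chosen by trial.

## Route

Step 1
Reactants: 1 genistein (5,7-dihydroxy-3-(4-hydroxyphenyl)-4H-chromen-4-one)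
Product: 2 8-formylgenistein (5,7-dihydroxy-3-(4-hydroxyphenyl)-4-oxo-4H-chromene-8-carbaldehyde)
Conditions: hexamethylenetetramine (3 equiv), AcOH, 100 °C, 4 h; then 3 M aq HCl, 80 °C, 30 min
Reagents that add atoms: hexamethylenetetramine, C1N2CN3CN1CN(C2)C3 (formyl carbon); water, O (formyl oxygen)
Why: Duff reaction: the iminium electrophile from protonated hexamethylenetetramine attacks the phloroglucinol-type ring A at C8, ortho to the free 7-OH (C6 lies between two hydroxyls, one locked in the C4=O chelate, and ring B is far less activated), and redox transfer plus hydrolysis gives the aldehyde, which deactivates the ring against a second formylation.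

Step 2
Reactants: 2 8-formylgenistein; 3 prenyl bromide (1-bromo-3-methylbut-2-ene)
Product: 4 8-formyl-6-prenylgenistein (5,7-dihydroxy-3-(4-hydroxyphenyl)-6-(3-methylbut-2-en-1-yl)-4-oxo-4H-chromene-8-carbaldehyde)
Conditions: 3 (1.3 equiv), NaOMe (1.1 equiv), MeOH, 0 °C to rt, 12 h
Reagents that add atoms: none
Why: Nuclear C-prenylation (C-alkylation of an ambident phenolate, as with diacylphloroglucinols): one equivalent of NaOMe deprotonates only the vinylogous-acid 7-OH, and in methanol its soft, hydrogen-bonded anion is alkylated at C6, the only free ring-A carbon, rather than at oxygen.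

Step 3
Reactants: 4 8-formyl-6-prenylgenistein
Product: 5 5-hydroxy-7-(methoxymethoxy)-3-[4-(methoxymethoxy)phenyl]-6-(3-methylbut-2-en-1-yl)-4-oxo-4H-chromene-8-carbaldehyde
Conditions: MOMCl (2.6 equiv), K2CO3 (4 equiv), acetone, rt, 6 h
Reagents that add atoms: chloromethyl methyl ether (MOMCl), COCCl
Why: Williamson-type O-alkylation (MOM protection): the acidic 7-OH and 4′-OH are alkylated while the 5-OH, chelated to C4=O, is left alone, and masking the 7-OH stops the aldehyde hydrazone of the next step from acting as an N,O-chelating ligand.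

Step 4
Reactants: 5 bis-MOM aldehyde; 6 methacrolein (2-methylprop-2-enal)
Product: 8 5-hydroxy-8-[(2S)-2-hydroxy-3-methylbut-3-en-1-yl]-7-(methoxymethoxy)-3-[4-(methoxymethoxy)phenyl]-6-(3-methylbut-2-en-1-yl)-4H-chromen-4-one, via hydrazone 7 (not isolated)
Conditions: N2H4·H2O (1.2 equiv), THF, rt, 1 h; then 6 (3 equiv), [RuCl2(p-cymene)]2 (2.5 mol%), Me-BPE (5.5 mol%, whichever enantiomer gives the S alcohol), K3PO4 (0.5 equiv), THF, 45 °C, 12 h, Ar
Reagents that add atoms: hydrazine hydrate, NN.O (supplies the two N atoms of 7 only; they leave as N2, so in 8 it leaves nothing but hydrogen)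
Why: Proposed new method: the N–H hydrazone 7, deprotonated on the ruthenium–diphosphine centre, reacts at carbon as a benzylic carbanion equivalent with ruthenium-bound methacrolein through a chair-like six-membered transition state (1,2-addition) and then loses N2, so two aldehyde carbons are joined and the former formyl carbon ends as CH2; the C2-symmetric bis(phospholane), a chiral analogue of the dmpe ligand of the closest known reaction (the [RuCl2(p-cymene)]2/dmpe/K3PO4-catalysed addition of aldehyde hydrazones to aldehydes and ketones, which tolerates protic groups and shows measurable induction with chiral diphosphines), is expected to differentiate the two faces of the enal carbonyl and so set the S carbinol centre.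

Step 5
Reactants: 8 bis-MOM S alcohol
Product: 9 target, 5,7-dihydroxy-8-[(2S)-2-hydroxy-3-methylbut-3-en-1-yl]-3-(4-hydroxyphenyl)-6-(3-methylbut-2-en-1-yl)-4H-chromen-4-one
Conditions: 3 M aq HCl/MeOH (1:6), 40 °C, 2 h
Reagents that add atoms: none
Why: Acid-catalysed acetal exchange (MOM cleavage) in methanol frees both phenols under conditions mild enough to leave the prenyl group, the allylic alcohol and its S centre untouched.

## Compound list

1 | genistein, 5,7-dihydroxy-3-(4-hydroxyphenyl)-4H-chromen-4-one | O=c1c(-c2ccc(O)cc2)coc2cc(O)cc(O)c12 | starting material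
2 | 8-formylgenistein, 5,7-dihydroxy-3-(4-hydroxyphenyl)-4-oxo-4H-chromene-8-carbaldehyde | O=Cc1c(O)cc(O)c2c(=O)c(-c3ccc(O)cc3)coc12 | intermediate
3 | prenyl bromide, 1-bromo-3-methylbut-2-ene | CC(C)=CCBr | starting material
4 | 8-formyl-6-prenylgenistein, 5,7-dihydroxy-3-(4-hydroxyphenyl)-6-(3-methylbut-2-en-1-yl)-4-oxo-4H-chromene-8-carbaldehyde | O=Cc1c(O)c(CC=C(C)C)c(O)c2c(=O)c(-c3ccc(O)cc3)coc12 | intermediate
5 | 5-hydroxy-7-(methoxymethoxy)-3-[4-(methoxymethoxy)phenyl]-6-(3-methylbut-2-en-1-yl)-4-oxo-4H-chromene-8-carbaldehyde | O=Cc1c(OCOC)c(CC=C(C)C)c(O)c2c(=O)c(-c3ccc(OCOC)cc3)coc12 | intermediate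
6 | methacrolein, 2-methylprop-2-enal | C=C(C)C=O | starting material
7 | (E)-hydrazone of aldehyde 5 (8-CH=N–NH2) | N/N=C/c1c(OCOC)c(CC=C(C)C)c(O)c2c(=O)c(-c3ccc(OCOC)cc3)coc12 | intermediate
8 | 5-hydroxy-8-[(2S)-2-hydroxy-3-methylbut-3-en-1-yl]-7-(methoxymethoxy)-3-[4-(methoxymethoxy)phenyl]-6-(3-methylbut-2-en-1-yl)-4H-chromen-4-one | C=C(C)[C@@H](O)Cc1c(OCOC)c(CC=C(C)C)c(O)c2c(=O)c(-c3ccc(OCOC)cc3)coc12 | intermediate
9 | 5,7-dihydroxy-8-[(2S)-2-hydroxy-3-methylbut-3-en-1-yl]-3-(4-hydroxyphenyl)-6-(3-methylbut-2-en-1-yl)-4H-chromen-4-one | C=C(C)[C@@H](O)Cc1c(O)c(CC=C(C)C)c(O)c2c(=O)c(-c3ccc(O)cc3)coc12 | target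

## Step count and risks

Total step count: 5. Longest linear sequence: 5 steps (1 → 2 → 4 → 5 → 8 → 9).

The three steps most likely to fail:

**Step 4.** The hydrazone addition to an enal on a hindered, doubly ortho-substituted aryl aldehyde is unproven, and the level of asymmetric induction is unknown. Likely failure modes are mixed azine formation with methacrolein, conjugate instead of 1,2-addition, Wolff–Kishner reduction to the 8-methyl compound, and low ee. The fallback moves stereocontrol from the C–C bond formation to a ketone reduction. Setting out from 5 and 6, the addition is run under the same [RuCl2(p-cymene)]2/K3PO4 conditions but with the achiral parent ligand dmpe (1,2-bis(dimethylphosphino)ethane), giving the racemic bis-MOM alcohol F1. Dess–Martin periodinane (NaHCO3, CH2Cl2, 0 °C) oxidises it to the isopropenyl ketone F2. Reduction with (R)-2-methyl-CBS-oxazaborolidine and catecholborane (toluene, −78 °C), with the isopropenyl group as the large substituent, should give the S alcohol and comes back to the route at 8; the configuration is checked by Mosher ester analysis.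

**Step 2.** O-prenylation at the 7-oxygen, double alkylation at C6 and solvolysis of prenyl bromide can leave the C-prenyl product in low yield. The fallback delivers the prenyl group by an O-to-C sigmatropic shift instead. Setting out from 2, the most acidic 7-OH is alkylated with 3-chloro-3-methylbut-1-yne (DBU, CuCl2 1 mol%, MeCN, 0 °C) to the 7-O-(2-methylbut-3-yn-2-yl) ether F3. Semihydrogenation (H2, Pd/CaCO3 poisoned with Pb(OAc)2, quinoline, EtOAc) gives the 7-O-(2-methylbut-3-en-2-yl) ether F4. Heating in toluene at 110 °C brings about the aromatic Claisen rearrangement to C6, the only unsubstituted ortho position, which turns the reverse-prenyl ether into the normal C-prenyl group and comes back to the route at 4.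

**Step 1.** The formylation may give the 6-formyl isomer, mixtures or diformylation. The fallback fixes both ring-A substituents by construction and bypasses step 2 as well. Setting out from 1, MOMCl/K2CO3 in acetone gives 7,4′-bis-O-MOM genistein F5. Allyl bromide with K2CO3 in DMF at 60 °C alkylates the chelated 5-OH to the 5-O-allyl ether F6. Claisen rearrangement in N,N-diethylaniline at 200 °C can only go to C6 and gives the 6-allyl-5-hydroxy compound F7. Cross-metathesis with 2-methylbut-2-ene (second-generation Grubbs catalyst RuCl2(=CHPh)(H2IMes)(PCy3), CH2Cl2, 40 °C) converts allyl into prenyl, giving 7,4′-bis-O-MOM-6-prenylgenistein F8. Dilute HCl in MeOH removes the MOM groups to give 6-prenylgenistein F9 (wighteone). Duff formylation (hexamethylenetetramine, AcOH, 90 °C; then aq HCl) then has only C8 left on ring A and comes back to the route at 4.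

## Further compounds

F1 | step 4 | racemic 5-hydroxy-8-(2-hydroxy-3-methylbut-3-en-1-yl)-7-(methoxymethoxy)-3-[4-(methoxymethoxy)phenyl]-6-(3-methylbut-2-en-1-yl)-4H-chromen-4-one | C=C(C)C(O)Cc1c(OCOC)c(CC=C(C)C)c(O)c2c(=O)c(-c3ccc(OCOC)cc3)coc12
F2 | step 4 | 5-hydroxy-7-(methoxymethoxy)-3-[4-(methoxymethoxy)phenyl]-6-(3-methylbut-2-en-1-yl)-8-(3-methyl-2-oxobut-3-en-1-yl)-4H-chromen-4-one | C=C(C)C(=O)Cc1c(OCOC)c(CC=C(C)C)c(O)c2c(=O)c(-c3ccc(OCOC)cc3)coc12
F3 | step 2 | 5-hydroxy-3-(4-hydroxyphenyl)-7-[(2-methylbut-3-yn-2-yl)oxy]-4-oxo-4H-chromene-8-carbaldehyde | O=Cc1c(OC(C)(C)C#C)cc(O)c2c(=O)c(-c3ccc(O)cc3)coc12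
F4 | step 2 | 5-hydroxy-3-(4-hydroxyphenyl)-7-[(2-methylbut-3-en-2-yl)oxy]-4-oxo-4H-chromene-8-carbaldehyde | O=Cc1c(OC(C)(C)C=C)cc(O)c2c(=O)c(-c3ccc(O)cc3)coc12
F5 | step 1 | 5-hydroxy-7-(methoxymethoxy)-3-[4-(methoxymethoxy)phenyl]-4H-chromen-4-one | O=c1c(-c2ccc(OCOC)cc2)coc2cc(OCOC)cc(O)c12
F6 | step 1 | 7-(methoxymethoxy)-3-[4-(methoxymethoxy)phenyl]-5-(prop-2-en-1-yloxy)-4H-chromen-4-one | O=c1c(-c2ccc(OCOC)cc2)coc2cc(OCOC)cc(OCC=C)c12
F7 | step 1 | 5-hydroxy-7-(methoxymethoxy)-3-[4-(methoxymethoxy)phenyl]-6-(prop-2-en-1-yl)-4H-chromen-4-one | O=c1c(-c2ccc(OCOC)cc2)coc2cc(OCOC)c(CC=C)c(O)c12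
F8 | step 1 | 5-hydroxy-7-(methoxymethoxy)-3-[4-(methoxymethoxy)phenyl]-6-(3-methylbut-2-en-1-yl)-4H-chromen-4-one | O=c1c(-c2ccc(OCOC)cc2)coc2cc(OCOC)c(CC=C(C)C)c(O)c12
F9 | step 1 | 6-prenylgenistein, 5,7-dihydroxy-3-(4-hydroxyphenyl)-6-(3-methylbut-2-en-1-yl)-4H-chromen-4-one | O=c1c(-c2ccc(O)cc2)coc2cc(O)c(CC=C(C)C)c(O)c12
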